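The six-membered ring C1–C2–C3–C4–C5–C8 of the bicyclo[3.2.1]octenone holds a 2-methoxyallyl unit, C2=C3(OMe)–C4(O), so C3 is disconnected as a carbene carbon from a norbornene that already contains C1, C2 and C4–C8. In one operation chloro(methoxy)carbene adds to the strained C2=C4 bond and the chlorocyclopropane opens: C2–C3 and C3–C4 form, the five-membered ring C1–C2–C4–C5–C8 grows to the six-membered one, and the enol ether plus a C4 leaving group arrive together. The precursor is a 1-allyl-5-exo-aryl-6-endo-methylnorbornene with a silyloxy group on the bridge carbon anti to the alkene, made by an auxiliary-controlled Diels–Alder reaction.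

Key step: step 11

Remarks on the chemistry (valid for all steps):
- Numbering: bicyclo[3.2.1]octenes carry the target numbering (C1 allyl bridgehead, C2=C3(OMe), C4, C5 bridgehead CH, C6 aryl, C7 methyl, C8 bridge). Norbornenes carry their own numbering (C1 allyl bridgehead, C2=C3, C4 bridgehead CH, C5 aryl, C6 methyl or acyl, C7 bridge).
- Design of the precursor: a dimethyl ketal on the bridge carbon would put a methoxy group over the exo face of the alkene. That is the only face left to the carbene, because the endo face is closed by the endo-methyl group. The bridge carbon is therefore carried through the key step as CH–OSiEt3 with hydrogen on the alkene side, and is oxidised to the ketone afterwards. Ring atoms and the bonds formed are unchanged.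
- Assumption: 1 is purchased (otherwise one step from furfural and CH2=CHCH2MgBr). Compounds 2–6 are racemic; this is immaterial because both stereocentres disappear in diene 7.
- Compounds 22 and 23 are drawn as the 4-exo alcohols; the C4 epimer, if formed, converges on 25.

Step 1
Reactants: 1 1-(furan-2-yl)but-3-en-1-ol (racemic)
Product: 2 trans-5-allyl-4-hydroxycyclopent-2-en-1-one (racemic)
Conditions: ZnCl2, dioxane–H2O, 80 °C
Reagents that add atoms: none
Why: Piancatelli rearrangement, in which ionisation of the furyl carbinol, hydration, ring opening and conrotatory 4π electrocyclisation should give the trans-4-hydroxy-5-substituted cyclopentenone; its two stereocentres are not needed later.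

Step 2
Reactants: 2 trans-5-allyl-4-hydroxycyclopent-2-en-1-one
Product: 5 trans-5-allyl-4,4-dimethoxycyclopent-2-en-1-ol (racemic), via silyloxy enone 3 (not isolated), via silyloxy ketal 4 (not isolated)
Conditions: Me3SiOCH3 (4 equiv), Me3SiOTf (cat.), CH2Cl2, −78 → −40 °C, pyridine quench; then K2CO3, CH3OH, 0 °C
Reagents that add atoms: methoxytrimethylsilane, CO[Si](C)(C)C
Why: Me3SiOTf-catalysed ketalisation of an enone with an alkoxysilane at low temperature, which should avoid conjugate addition and double-bond shift, the hydroxyl being held as a transient silyl ether that methanolysis frees.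

Step 3
Reactants: 5 trans-5-allyl-4,4-dimethoxycyclopent-2-en-1-ol
Product: 7 1-allyl-5,5-dimethoxycyclopenta-1,3-diene, via allylic mesylate 6 (not isolated)
Conditions: CH3SO2Cl, Et3N, CH2Cl2, −20 °C; then DBU, −20 → 0 °C; cold pentane extraction, solution used at once
Reagents that add atoms: none
Why: sulfonylation followed by base-induced 1,2-elimination, for which the allyl-bearing carbon offers the only β-hydrogen, so a single diene can form (an allylic chloride from chloride return would give the same diene by 1,2- or 1,4-elimination); the ketal carbon blocks 1,5-hydrogen shifts and the diene is kept cold because it can dimerise.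

Step 4
Reactants: 8 (E)-3,4-dimethoxycinnamic acid; 9 (R)-4-benzyloxazolidin-2-one
Product: 11 (R)-4-benzyl-3-[(E)-3-(3,4-dimethoxyphenyl)acryloyl]oxazolidin-2-one, via mixed pivalic anhydride 10 (not isolated)
Conditions: (CH3)3CCOCl, Et3N, THF, −20 °C; then 9, LiCl, −20 °C → rt
Reagents that add atoms: none
Why: N-acylation of the oxazolidinone through the mixed anhydride under LiCl/Et3N activation, which leaves the E-alkene untouched.

Step 5
Reactants: 7 1-allyl-5,5-dimethoxycyclopenta-1,3-diene (3 equiv); 11 (R)-4-benzyl-3-[(E)-3-(3,4-dimethoxyphenyl)acryloyl]oxazolidin-2-one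
Product: 12 (4R)-4-benzyl-3-{[1-allyl-5-exo-(3,4-dimethoxyphenyl)-7,7-dimethoxybicyclo[2.2.1]hept-2-en-6-endo-yl]carbonyl}oxazolidin-2-one
Conditions: Et2AlCl (1.6 equiv), CH2Cl2, −40 → −10 °C; 1 M HCl quench
Reagents that add atoms: none
Why: Lewis-acid-promoted Diels–Alder reaction of the Al-chelated s-cis imide, in which the β-carbon leads bond formation at the unsubstituted diene terminus (acyl carbon next to the allyl bridgehead), the chelated acyl group sits endo (aryl exo), and the benzyl group of the (R)-auxiliary shields one dienophile face, so that C1, C4, C5 and C6 are all set here.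

Step 6
Reactants: 12 Diels–Alder imide
Product: 13 [1-allyl-5-exo-(3,4-dimethoxyphenyl)-7,7-dimethoxybicyclo[2.2.1]hept-2-en-6-endo-yl]methanol
Conditions: LiBH4, CH3OH (1.1 equiv), THF, 0 °C
Reagents that add atoms: none
Why: reductive cleavage of the N-acyl oxazolidinone to the primary alcohol with return of the auxiliary; ketal, alkenes and all stereocentres are untouched.

Step 7
Reactants: 13 primary alcohol
Product: 14 [1-allyl-5-exo-(3,4-dimethoxyphenyl)-7,7-dimethoxybicyclo[2.2.1]hept-2-en-6-endo-yl]methyl 4-methylbenzenesulfonate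
Conditions: TsCl, Et3N, DMAP (cat.), CH2Cl2, 0 °C → rt
Reagents that add atoms: p-toluenesulfonyl chloride, Cc1ccc(cc1)S(Cl)(=O)=O
Why: sulfonylation of a primary alcohol, which turns the former acyl carbon into a leaving group for hydride.

Step 8
Reactants: 14 ketal tosylate
Product: 15 [1-allyl-5-exo-(3,4-dimethoxyphenyl)-7-oxobicyclo[2.2.1]hept-2-en-6-endo-yl]methyl 4-methylbenzenesulfonate
Conditions: 5% aq. H2SO4, THF, rt → 40 °C
Reagents that add atoms: water, O
Why: acid-catalysed ketal hydrolysis, assisted by the C2=C3 π bond in the ionisation at C7; the primary tosylate, the arene and the isolated alkenes should tolerate dilute acid at this temperature.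

Step 9
Reactants: 15 keto tosylate
Product: 17 1-allyl-5-exo-(3,4-dimethoxyphenyl)-6-endo-methylbicyclo[2.2.1]hept-2-en-7-anti-ol (OH anti to C2=C3), via hydroxy tosylate 16 (not isolated)
Conditions: LiEt3BH (4 equiv), THF, 0 °C → rt
Reagents that add atoms: none
Why: hydride reduction doing two jobs: the C7 ketone is attacked from the alkene side because the other face is screened by the exo-aryl group (this sets C7 with OH anti to the alkene), and the primary tosylate is displaced by hydride (SN2) to give the C6 methyl group.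

Step 10
Reactants: 17 anti-7-ol
Product: 18 1-allyl-5-exo-(3,4-dimethoxyphenyl)-6-endo-methyl-7-anti-(triethylsilyloxy)bicyclo[2.2.1]hept-2-ene
Conditions: Et3SiOSO2CF3, 2,6-lutidine, CH2Cl2, −78 → 0 °C
Reagents that add atoms: triethylsilyl trifluoromethanesulfonate, CC[Si](CC)(CC)OS(=O)(=O)C(F)(F)F
Why: silylation of a hindered secondary alcohol with a silyl triflate; the ether tolerates CH3Li and leaves only hydrogen on the alkene side of the bridge carbon.

Step 11
Reactants: 18 silyl ether precursor; 19 dichloromethyl methyl ether (4 equiv)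
Product: 21 1-allyl-4-exo-chloro-6-exo-(3,4-dimethoxyphenyl)-3-methoxy-7-endo-methyl-8-(triethylsilyloxy)bicyclo[3.2.1]oct-2-ene (silyloxy on the C6–C7 side), via chloromethoxy cyclopropane 20 (not isolated)
Conditions: Et2O, −15 °C; CH3Li·LiI (3.5 equiv, Et2O) added over 2 h; then rt
Reagents that add atoms: none
Why: CH3Li deprotonates 19 to the carbenoid LiCCl2OCH3, which transfers chloro(methoxy)carbene to the strained C2=C4 bond (norbornene C2=C3) in a [2+1] addition, and the cyclopropane 20 with chlorine on the C8 side ionises with disrotatory 2π-electrocyclic opening to a 2-methoxyallyl cation that chloride recaptures. The closest known reaction types are the dihalocarbene ring expansion of norbornenes to 3,4-dihalobicyclo[3.2.1]oct-2-enes and the ring enlargement of cycloalkenes to 2-alkoxyallyl halides with this carbenoid. The six-membered ring C1–C2–C3–C4–C5–C8 is closed by one-carbon insertion: C3 bridges C2 and C4 of the five-membered ring C1–C2–C4–C5–C8 and the shared C2–C4 bond is then cleaved. The only new stereocentre, C4, should carry chlorine exo because chloride returns within the ion pair on the face it left; this configuration is not relied on, since C4 is oxidised in step 13. The step needs the carbene to take the ring alkene and not the allyl group (ring strain and cis-disubstitution favour it over a monosubstituted alkene, and CH3Li is added slowly to an excess of 19), to add on the exo face (the endo face is closed by the endo-methyl group and the bridge carbon shows only hydrogen to the exo face), and chloride to return at C4 and not at C2 (C2 adjoins the quaternary bridgehead C1). If the epimer of 20 with chlorine turned away from C8 persists, warming with LiCl should equilibrate it through the methoxy-stabilised cyclopropyl cation.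

Step 12
Reactants: 21 allylic chloride
Product: 23 1-allyl-6-exo-(3,4-dimethoxyphenyl)-3-methoxy-7-endo-methylbicyclo[3.2.1]oct-2-ene-4-exo,8-diol (8-OH on the C6–C7 side), via silyloxy allylic alcohol 22 (not isolated)
Conditions: Ag2CO3, acetone–H2O, rt, dark; filtration; then Bu4NF, THF, rt
Reagents that add atoms: water, O
Why: silver-assisted SN1 hydrolysis of the 2-methoxyallyl chloride under carbonate buffer (enol ether preserved), with water entering at C4 and not at the neopentyl-like C2 and from the open exo face, followed by fluoride cleavage of the Si–O bond.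

Step 13
Reactants: 23 diol
Product: 25 1-allyl-6-exo-(3,4-dimethoxyphenyl)-3-methoxy-7-endo-methylbicyclo[3.2.1]oct-2-ene-4,8-dione, via hydroxy enone 24 (not isolated)
Conditions: Dess–Martin periodinane (3 equiv), NaHCO3, CH2Cl2, 0 °C → rt
Reagents that add atoms: none
Why: Dess–Martin oxidation of both secondary alcohols under bicarbonate buffer, the allylic C4 alcohol first and the bridge alcohol second; the C5 bridgehead between the two carbonyls cannot enolise, so no stereocentre is at risk.

Step 14
Reactants: 25 enedione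
Product: 26 (1R,4R,5S,6S,7S)-1-allyl-6-(3,4-dimethoxyphenyl)-4-hydroxy-3-methoxy-7-methylbicyclo[3.2.1]oct-2-en-8-one (target)
Conditions: NaBH4 (1 equiv), CeCl3·7H2O, CH3OH, −78 °C; aq. NH4Cl quench
Reagents that add atoms: none
Why: Luche reduction, which should reduce the conjugated C4 carbonyl in 1,2 fashion while the strained non-conjugated C8 carbonyl is held as its hemiketal in the medium; hydride enters C4 from the exo face (the side of the flat C8 carbonyl), the endo face being screened by the C6–C7 bridge, which sets C4 as the endo (equatorial) alcohol.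

Compound list
1 | 1-(furan-2-yl)but-3-en-1-ol (racemic) | C=CCC(O)c1ccco1 | starting material
2 | trans-5-allyl-4-hydroxycyclopent-2-en-1-one (racemic, one enantiomer drawn) | C=CC[C@H]1[C@H](O)C=CC1=O | intermediate
3 | trans-5-allyl-4-(trimethylsilyloxy)cyclopent-2-en-1-one (racemic) | C=CC[C@H]1[C@H](O[Si](C)(C)C)C=CC1=O | intermediate
4 | trans-5-allyl-4,4-dimethoxy-1-(trimethylsilyloxy)cyclopent-2-ene (racemic) | C=CC[C@H]1[C@H](O[Si](C)(C)C)C=CC1(OC)OC | intermediate
5 | trans-5-allyl-4,4-dimethoxycyclopent-2-en-1-ol (racemic) | C=CC[C@H]1[C@H](O)C=CC1(OC)OC | intermediate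
6 | trans-5-allyl-4,4-dimethoxycyclopent-2-en-1-yl methanesulfonate (racemic) | C=CC[C@H]1[C@H](OS(C)(=O)=O)C=CC1(OC)OC | intermediate
7 | 1-allyl-5,5-dimethoxycyclopenta-1,3-diene | C=CCC1=CC=CC1(OC)OC | intermediate
8 | (E)-3,4-dimethoxycinnamic acid | COc1ccc(/C=C/C(=O)O)cc1OC | starting material
9 | (R)-4-benzyloxazolidin-2-one | O=C1N[C@H](Cc2ccccc2)CO1 | starting material
10 | (E)-3-(3,4-dimethoxyphenyl)acrylic pivalic anhydride | COc1ccc(/C=C/C(=O)OC(=O)C(C)(C)C)cc1OC | intermediate
11 | (R)-4-benzyl-3-[(E)-3-(3,4-dimethoxyphenyl)acryloyl]oxazolidin-2-one | COc1ccc(/C=C/C(=O)N2[C@H](Cc3ccccc3)COC2=O)cc1OC | intermediate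
12 | (4R)-4-benzyl-3-{[1-allyl-5-exo-(3,4-dimethoxyphenyl)-7,7-dimethoxybicyclo[2.2.1]hept-2-en-6-endo-yl]carbonyl}oxazolidin-2-one | C=CC[C@@]12C=C[C@@H](C1(OC)OC)[C@@H](c1ccc(OC)c(OC)c1)[C@@H]2C(=O)N1[C@H](Cc2ccccc2)COC1=O | intermediate
13 | [1-allyl-5-exo-(3,4-dimethoxyphenyl)-7,7-dimethoxybicyclo[2.2.1]hept-2-en-6-endo-yl]methanol | C=CC[C@@]12C=C[C@@H](C1(OC)OC)[C@@H](c1ccc(OC)c(OC)c1)[C@@H]2CO | intermediate
14 | tosylate of 13 | C=CC[C@@]12C=C[C@@H](C1(OC)OC)[C@@H](c1ccc(OC)c(OC)c1)[C@@H]2COS(=O)(=O)c1ccc(C)cc1 | intermediate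
15 | [1-allyl-5-exo-(3,4-dimethoxyphenyl)-7-oxobicyclo[2.2.1]hept-2-en-6-endo-yl]methyl 4-methylbenzenesulfonate | C=CC[C@@]12C=C[C@@H](C1=O)[C@@H](c1ccc(OC)c(OC)c1)[C@@H]2COS(=O)(=O)c1ccc(C)cc1 | intermediate
16 | 7-anti-hydroxy analogue of 15 (OH anti to C2=C3) | C=CC[C@@]12C=C[C@@H]([C@@H]1O)[C@@H](c1ccc(OC)c(OC)c1)[C@@H]2COS(=O)(=O)c1ccc(C)cc1 | intermediate
17 | 1-allyl-5-exo-(3,4-dimethoxyphenyl)-6-endo-methylbicyclo[2.2.1]hept-2-en-7-anti-ol | C=CC[C@@]12C=C[C@@H]([C@@H]1O)[C@@H](c1ccc(OC)c(OC)c1)[C@@H]2C | intermediate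
18 | 1-allyl-5-exo-(3,4-dimethoxyphenyl)-6-endo-methyl-7-anti-(triethylsilyloxy)bicyclo[2.2.1]hept-2-ene (key-step precursor) | C=CC[C@@]12C=C[C@@H]([C@@H]1O[Si](CC)(CC)CC)[C@@H](c1ccc(OC)c(OC)c1)[C@@H]2C | intermediate
19 | dichloromethyl methyl ether | COC(Cl)Cl | starting material
20 | exo-fused 3-chloro-3-methoxytricyclo[3.2.1.0(2,4)]octane from 18 (Cl toward C8, OMe away) | C=CC[C@@]12[C@H]3[C@](Cl)(OC)[C@H]3[C@@H]([C@@H]1O[Si](CC)(CC)CC)[C@@H](c1ccc(OC)c(OC)c1)[C@@H]2C | intermediate
21 | 1-allyl-4-exo-chloro-6-exo-(3,4-dimethoxyphenyl)-3-methoxy-7-endo-methyl-8-(triethylsilyloxy)bicyclo[3.2.1]oct-2-ene (key-step product) | C=CC[C@@]12C=C(OC)[C@@H](Cl)[C@@H]([C@@H]1O[Si](CC)(CC)CC)[C@@H](c1ccc(OC)c(OC)c1)[C@@H]2C | intermediate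
22 | 4-exo-hydroxy analogue of 21 | C=CC[C@@]12C=C(OC)[C@@H](O)[C@@H]([C@@H]1O[Si](CC)(CC)CC)[C@@H](c1ccc(OC)c(OC)c1)[C@@H]2C | intermediate
23 | 1-allyl-6-exo-(3,4-dimethoxyphenyl)-3-methoxy-7-endo-methylbicyclo[3.2.1]oct-2-ene-4-exo,8-diol | C=CC[C@@]12C=C(OC)[C@@H](O)[C@@H]([C@@H]1O)[C@@H](c1ccc(OC)c(OC)c1)[C@@H]2C | intermediate
24 | 1-allyl-6-exo-(3,4-dimethoxyphenyl)-8-hydroxy-3-methoxy-7-endo-methylbicyclo[3.2.1]oct-2-en-4-one | C=CC[C@@]12C=C(OC)C(=O)[C@@H]([C@@H]1O)[C@@H](c1ccc(OC)c(OC)c1)[C@@H]2C | intermediate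
25 | 1-allyl-6-exo-(3,4-dimethoxyphenyl)-3-methoxy-7-endo-methylbicyclo[3.2.1]oct-2-ene-4,8-dione | C=CC[C@@]12C=C(OC)C(=O)[C@@H](C1=O)[C@@H](c1ccc(OC)c(OC)c1)[C@@H]2C | intermediate
26 | (1R,4R,5S,6S,7S)-1-allyl-6-(3,4-dimethoxyphenyl)-4-hydroxy-3-methoxy-7-methylbicyclo[3.2.1]oct-2-en-8-one (4-endo-OH, 6-exo-aryl, 7-endo-methyl) | C=CC[C@@]12C=C(OC)[C@H](O)[C@@H](C1=O)[C@@H](c1ccc(OC)c(OC)c1)[C@@H]2C | target

Total step count: 14. Longest linear sequence: 13 steps (steps 1–3 and 5–14; step 4 is the side branch).

Steps most likely to fail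

1. Step 11. The carbenoid may be consumed by CH3Li or by the allyl group faster than it adds to the ring alkene, or the adduct may form mainly as the cyclopropane epimer that cannot open. The fallback sets out from 18 and comes back at 22. Dibromocarbene from CHBr3 and KOC(CH3)3 in pentane at 0 °C, the classical ring expansion of norbornenes, should give the 3-bromo-4-exo-bromo ring-expanded silyl ether F1. Ag2CO3 in aqueous acetone should then hydrolyse the allylic bromide to the 3-bromo-4-exo-ol F2. Copper-catalysed methoxylation of the vinyl bromide (NaOCH3, CuBr, N-methylpyrrolidone–CH3OH, 110 °C; Ullmann-type vinyl ether formation) gives 22, which is desilylated to 23 as in step 12.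

2. Step 5. Cycloaddition at the substituted diene terminus may be slow, so that diene dimerisation wins or endo and facial control erode at the temperature needed. The fallback sets out from 7 and comes back at 13. Iminium activation gives a more reactive dienophile: (E)-3,4-dimethoxycinnamaldehyde with (5R)-5-benzyl-2,2,3-trimethylimidazolidin-4-one hydrochloride (cat.) in CH3OH–H2O at rt should give the 6-endo-carbaldehyde F3, the exo-formyl isomer being removed by chromatography. NaBH4 in CH3OH then reduces it to 13.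

3. Step 14. Hydride may be delivered to the strained C8 carbonyl in competition with C4, or both carbonyls may be reduced. The fallback sets out from 25 and comes back at 26. Excess NaBH4 with CeCl3·7H2O reduces both carbonyls to the 4-endo,8-diol F4. The less hindered C4 hydroxyl is silylated selectively (Et3SiCl, imidazole, CH2Cl2, −20 °C) to the 4-O-triethylsilyl ether F5. Dess–Martin oxidation of the remaining bridge alcohol gives the 8-ketone F6, and Bu4NF buffered with CH3CO2H in THF at 0 °C frees 26.

Further compounds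
F1 | step 11 | 1-allyl-3-bromo-4-exo-bromo-6-exo-(3,4-dimethoxyphenyl)-7-endo-methyl-8-(triethylsilyloxy)bicyclo[3.2.1]oct-2-ene | C=CC[C@@]12C=C(Br)[C@@H](Br)[C@@H]([C@@H]1O[Si](CC)(CC)CC)[C@@H](c1ccc(OC)c(OC)c1)[C@@H]2C
F2 | step 11 | 1-allyl-3-bromo-6-exo-(3,4-dimethoxyphenyl)-7-endo-methyl-8-(triethylsilyloxy)bicyclo[3.2.1]oct-2-en-4-exo-ol | C=CC[C@@]12C=C(Br)[C@@H](O)[C@@H]([C@@H]1O[Si](CC)(CC)CC)[C@@H](c1ccc(OC)c(OC)c1)[C@@H]2C
F3 | step 5 | 1-allyl-5-exo-(3,4-dimethoxyphenyl)-7,7-dimethoxybicyclo[2.2.1]hept-2-ene-6-endo-carbaldehyde | C=CC[C@@]12C=C[C@@H](C1(OC)OC)[C@@H](c1ccc(OC)c(OC)c1)[C@@H]2C=O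
F4 | step 14 | 1-allyl-6-exo-(3,4-dimethoxyphenyl)-3-methoxy-7-endo-methylbicyclo[3.2.1]oct-2-ene-4-endo,8-diol | C=CC[C@@]12C=C(OC)[C@H](O)[C@@H]([C@@H]1O)[C@@H](c1ccc(OC)c(OC)c1)[C@@H]2C
F5 | step 14 | 4-endo-O-triethylsilyl ether of F4 | C=CC[C@@]12C=C(OC)[C@H](O[Si](CC)(CC)CC)[C@@H]([C@@H]1O)[C@@H](c1ccc(OC)c(OC)c1)[C@@H]2C
F6 | step 14 | 1-allyl-6-exo-(3,4-dimethoxyphenyl)-3-methoxy-7-endo-methyl-4-endo-(triethylsilyloxy)bicyclo[3.2.1]oct-2-en-8-one | C=CC[C@@]12C=C(OC)[C@H](O[Si](CC)(CC)CC)[C@@H](C1=O)[C@@H](c1ccc(OC)c(OC)c1)[C@@H]2C
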